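The route rests on cutting the C3–C4 bond of ring A (labdane numbering, see remarks). This maps ring B with C5, the C17 methyl and the gem-dimethyl carbon C4 onto (R)-carvone, whose isopropenyl group becomes C4. The key step exploits that C4 is a quaternary carbon bearing two methyls beside the trans C5–C10 ring fusion: iron-hydride hydrogen-atom transfer converts the isopropenyl group into the tertiary C4 radical, which closes ring A by 6-endo addition to C3 of a vinyl sulfone and so delivers the trans-decalin enone in one operation. Its precursor is carvone alkylated twice at C10, with the C20 methyl and a 2-(phenylsulfonyl)allyl arm (C1–C3) anti to the isopropenyl group.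

Key step: step 4

Remarks
- Numbering: labdane numbering is used for all intermediates. Ring A is C1–C5 plus C10 and ring B is C5–C10. C6 carries the acetoxy group, C8 the C17 methyl and C10 the C20 methyl; C9 is the decalin spiro carbon. C11 and C12 are the ether-ring CH2 groups and C13 is the ether–lactone spiro carbon. C14 is the lactone CH2, C15 the lactone carbonyl and C16 the lactone OCH2. β is the face of the C20 methyl, α the opposite face.
- Assumption: the sulfone-bearing C2 centre is temporary; it is drawn as the expected equatorial (2α) epimer and its configuration has no bearing on the outcome.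
- Assumption: reagents that contribute non-hydrogen atoms to a product are numbered as starting materials.

Step 1
Reactants: 1 (R)-(−)-carvone; 2 iodomethane
Product: 4 α′-methylcarvone (C10-epimer mixture; methyl trans to isopropenyl predominant), via carvone lithium enolate 3 (not isolated)
Conditions: LiN(iPr)2, THF, −78 °C; then MeI, −78 → 0 °C
Reagents that add atoms: iodomethane, CI
Why: Kinetic deprotonation of the cross-conjugated enone at the α′ methylene (C10) followed by SN2 methylation is a standard enolate alkylation, and the C10 centre so formed is of no consequence because step 2 flattens it again.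

Step 2
Reactants: 4 α′-methylcarvone; 5 2,3-dibromopropene
Product: 7 α′-(2-bromoallyl)-α′-methylcarvone (5S,6S in carvone numbering; bromoallyl arm anti to isopropenyl), via methylcarvone lithium enolate 6 (not isolated)
Conditions: LiN(iPr)2, THF, −78 °C; then 2,3-dibromopropene, DMPU, −78 → −20 °C
Reagents that add atoms: 2,3-dibromopropene, C=C(Br)CBr
Why: Enolate alkylation of the tetrasubstituted enolate occurs at the allylic bromide only (the vinylic C–Br bond is inert to SN2), and the electrophile approaches anti to the neighbouring C5 isopropenyl group, which sets the quaternary C10 with the methyl (C20) syn and the C1 arm anti to that group.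

Step 3
Reactants: 7 α′-(2-bromoallyl)-α′-methylcarvone; 8 sodium benzenesulfinate
Product: 9 α′-methyl-α′-[2-(phenylsulfonyl)allyl]carvone (5S,6S)
Conditions: PhSO2Na (1.5 equiv), CuI (10 mol %), L-proline sodium salt (20 mol %), DMSO, 90 °C
Reagents that add atoms: sodium benzenesulfinate, [Na+].[O-]S(=O)c1ccccc1
Why: Copper-catalysed Ullmann-type C–S coupling of a vinyl bromide with a sulfinate salt (attack through sulfur) gives the vinyl sulfone without touching the enone, the isopropenyl group or either stereocentre.

Step 4
Reactants: 9 α′-methyl-α′-[2-(phenylsulfonyl)allyl]carvone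
Product: 10 trans-fused sulfonyl enone (2α-phenylsulfonyl-4,4,8,10-tetramethyl-trans-decal-7-en-9-one; 5α-H, 10β-CH3)
Conditions: Fe(acac)3 (0.5 equiv), PhSiH3 (2.5 equiv), EtOH/ethylene glycol 5:1, 60 °C, 0.02 M
Reagents that add atoms: none
Why: An iron hydride formed from Fe(acac)3 and PhSiH3 delivers a hydrogen atom to the terminal CH2 of the isopropenyl group, which becomes the second methyl on C4 and leaves the nucleophilic tertiary C4 radical; the radical adds to C3, the unsubstituted terminus of the vinyl sulfone, and the α-sulfonyl radical at C2 is reduced by divalent iron to the carbanion and protonated by ethanol, which regenerates trivalent iron. The closest known reaction type is the iron-hydride reductive coupling of an unactivated donor olefin with an electron-poor acceptor olefin (a hydrogen-atom-transfer Giese reaction), run here intramolecularly. Ring A closes in the 6-endo-trig mode through a chair-like transition state, because the alternative 5-exo attack would have to occur at C2, the sulfonyl-substituted internal carbon, against both the steric and the polar preference of the nucleophilic radical. The only new stereocentre, C2, is set by protonation from the axial direction so that the sulfone sits equatorial (2α), and it is temporary; the trans ring fusion is inherited from the anti arrangement of the two arms in 9, which react from a trans-diequatorial conformer. The step needs hydrogen-atom transfer to the electron-neutral 1,1-disubstituted isopropenyl alkene rather than to the trisubstituted enone or the electron-poor vinyl sulfone, which the known preference of iron hydrides for electron-rich terminal alkenes secures, and it needs cyclisation to outrun reduction of the radical, which high dilution and the polarity match between radical and acceptor secure.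

Step 5
Reactants: 10 trans-fused sulfonyl enone; 11 tert-butyl hydroperoxide
Product: 12 sulfonyl ene-dione (2α-phenylsulfonyl-trans-decal-7-ene-6,9-dione)
Conditions: Pd(OH)2/C (5 mol %), t-BuOOH (5 equiv), K2CO3 (0.25 equiv), CH2Cl2, 4 °C → rt
Reagents that add atoms: tert-butyl hydroperoxide, CC(C)(C)OO
Why: Palladium-mediated tert-butylperoxy-radical γ-oxidation of an α,β-enone to the 1,4-ene-dione can only occur at C6, the sole γ-CH2 (C10 is quaternary), creates no stereocentre, and leaves the sulfone untouched, which is deliberately kept because reductive C–S cleavage would not spare the enone.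

Step 6
Reactants: 12 sulfonyl ene-dione
Product: 14 sulfonyl 6,9-dione (8α-methyl; 8β-H), via C8-epimeric dione mixture 13 (not isolated)
Conditions: Zn dust, AcOH, rt; then K2CO3, MeOH, rt
Reagents that add atoms: none
Why: Zinc in acetic acid reduces the electron-poor ene-dione double bond (dissolving-metal conjugate reduction) without affecting the sulfone, and base equilibration through the C9 enolate then puts the C17 methyl equatorial (8α, 8β-H), since an 8β methyl would be syn-diaxial to C20, while the trans ring fusion is also the stable arrangement at the enolisable C5.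

Step 7
Reactants: 14 sulfonyl 6,9-dione
Product: 15 sulfonyl 6β-hydroxy-9-ketone
Conditions: NaBH4 (1.0 equiv), MeOH/CH2Cl2 1:1, −40 → −10 °C
Reagents that add atoms: none
Why: Borohydride reduction should select the C6 carbonyl (flanked by C5–H and the C7 methylene) over the C9 carbonyl (flanked by quaternary C10 and the methyl-bearing C8), and hydride enters from the α face because the β face of C6 is closed by the syn-axial C20 and 4β methyls, giving the axial 6β alcohol.

Step 8
Reactants: 15 sulfonyl 6β-hydroxy-9-ketone; 16 (4-bromobut-1-yn-1-yl)trimethylsilane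
Product: 17 6β,9α-diol bearing a 9β-[4-(trimethylsilyl)but-3-ynyl] chain (2α-sulfone retained)
Conditions: Me3SiC≡CCH2CH2MgBr (from 16 and Mg, THF; 4 equiv), anhydrous CeCl3, THF, −78 → 0 °C; aq. NH4Cl
Reagents that add atoms: [4-(trimethylsilyl)but-3-yn-1-yl]magnesium bromide, C[Si](C)(C)C#CCC[Mg]Br (made from 16, C[Si](C)(C)C#CCCBr)
Why: Organocerium 1,2-addition to a hindered, enolisable ketone suppresses enolisation at C8, β-hydride reduction and α-sulfonyl deprotonation, and the nucleophile enters equatorially, as is usual for 2,2,6-trisubstituted cyclohexanones and 9-oxo decalones of this type, avoiding the syn-axial α-hydrogens at C1, C5 and C7 and giving the axial 9α alcohol with C11 β.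

Step 9
Reactants: 17 silylated sulfonyl diol
Product: 19 9β-(but-3-ynyl)-6β,9α-diol, via desilylated sulfonyl diol 18 (not isolated)
Conditions: K2CO3, MeOH, rt; then Mg turnings (I2-activated), MeOH, 50 °C
Reagents that add atoms: none
Why: Carbonate-mediated methanolysis frees the terminal alkyne and magnesium in methanol then cleaves the alkyl–sulfonyl bond by single-electron transfer (reductive desulfonylation), a step placed here because diol 18 has no carbonyl or conjugated alkene to compete for electrons, and it turns the temporary C2 centre into a CH2 group.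

Step 10
Reactants: 19 9β-(but-3-ynyl)-6β,9α-diol; 20 acetic anhydride
Product: 21 6β-acetoxy-9β-(but-3-ynyl)-9α-ol
Conditions: Ac2O, DMAP, pyridine, rt → 40 °C
Reagents that add atoms: acetic anhydride, CC(=O)OC(C)=O
Why: DMAP-catalysed acylation esterifies only the secondary 6β-hydroxyl, the tertiary 9α-hydroxyl being inert under these conditions, and doing it now protects C6–OH from the acid chloride of step 12 with retention at C6.

Step 11
Reactants: 21 6β-acetoxy-9β-(but-3-ynyl)-9α-ol
Product: 22 spiro enol ether (6β-acetoxy-9α,13-epoxy-13(16)-ene; 2-methyleneoxolane spiro-fused at C9)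
Conditions: AuCl (5 mol %), K2CO3 (10 mol %), MeCN, rt; filtration through basic alumina
Reagents that add atoms: none
Why: Gold-catalysed 5-exo-dig hydroalkoxylation (cycloisomerisation of a 4-alkyn-1-ol) lets the tertiary 9α-hydroxyl add to the internal alkyne carbon C13 in the Markovnikov sense, the base preventing migration of the exocyclic double bond into the ring, and the spiro centre C9 keeps its configuration because the C9–O bond is not broken.

Step 12
Reactants: 22 spiro enol ether; 23 dichloroacetyl chloride
Product: 24 spiro α,α-dichlorocyclobutanone (C14 = CCl2 on C13, facing C8; C15 = C=O on C16; C16 facing C10)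
Conditions: Et3N (3 equiv), hexane/Et2O, 0 °C; Cl2CHCOCl (2 equiv) added over 2 h; → rt
Reagents that add atoms: dichloroacetyl chloride, ClC(Cl)C(Cl)=O (delivered as dichloroketene, ClC(Cl)=C=O)
Why: Thermal [2+2] cycloaddition of dichloroketene to the electron-rich enol ether joins the nucleophilic methylene C16 to the ketene carbonyl carbon (C15) and the CCl2 carbon (C14) to C13, and C13 is set by approach of the ketene to the face of the oxolane ring that looks toward the tertiary C8 and away from quaternary C10 with its C20 methyl and ring A, a bias that is expected to be moderate so that the C13 epimer is removed by chromatography.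

Step 13
Reactants: 24 spiro α,α-dichlorocyclobutanone; 25 3-chloroperoxybenzoic acid
Product: 26 14,14-dichloro derivative of the target (α,α-dichloro-γ-lactone)
Conditions: mCPBA, NaHCO3, CH2Cl2, 0 °C → rt
Reagents that add atoms: 3-chloroperoxybenzoic acid, OOC(=O)c1cccc(Cl)c1
Why: Baeyer–Villiger oxidation of the strained, electrophilic dichlorocyclobutanone proceeds with migration of the unhalogenated CH2 (C16), because the chlorines make C14 a poor migrating group, so oxygen enters between C15 and C16, and C13 is not involved and keeps its configuration.

Step 14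
Reactants: 26 14,14-dichloro derivative of the target
Product: 27 target
Conditions: Bu3SnH (2.5 equiv), AIBN (cat.), toluene, 90 °C
Reagents that add atoms: none
Why: Tin hydride radical-chain hydrodechlorination removes both α-chlorines under neutral conditions, which avoids the β-elimination of the C13 ether oxygen that an enolate-forming reductant could cause, and no stereocentre is affected.

Compound list
1 | (R)-(−)-carvone | CC1=CC[C@H](CC1=O)C(C)=C | starting material
2 | iodomethane | CI | starting material
3 | carvone lithium enolate (cross-conjugated dienolate from deprotonation at C10) | CC1=CC[C@@H](C(C)=C)C=C1O[Li] | intermediate (not isolated)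
4 | α′-methylcarvone, (5R)-2,6-dimethyl-5-(prop-1-en-2-yl)cyclohex-2-en-1-one, C6 epimers in carvone numbering (major trans 5R,6S epimer drawn) | CC1=CC[C@@H](C(C)=C)[C@H](C)C1=O | intermediate
5 | 2,3-dibromopropene | C=C(Br)CBr | starting material
6 | methylcarvone lithium enolate (tetrasubstituted C9=C10 enolate) | CC1=CC[C@@H](C(C)=C)C(C)=C1O[Li] | intermediate (not isolated)
7 | (5S,6S)-6-(2-bromoprop-2-en-1-yl)-2,6-dimethyl-5-(prop-1-en-2-yl)cyclohex-2-en-1-one (bromoallyl anti, methyl syn to isopropenyl) | CC1=CC[C@@H](C(C)=C)[C@](C)(CC(Br)=C)C1=O | intermediate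
8 | sodium benzenesulfinate | [Na+].[O-]S(=O)c1ccccc1 | starting material
9 | (5S,6S)-2,6-dimethyl-6-[2-(phenylsulfonyl)prop-2-en-1-yl]-5-(prop-1-en-2-yl)cyclohex-2-en-1-one (key-step precursor) | CC1=CC[C@@H](C(C)=C)[C@](C)(CC(=C)S(=O)(=O)c2ccccc2)C1=O | intermediate
10 | (4aS,7S,8aS)-2,5,5,8a-tetramethyl-7-(phenylsulfonyl)-4a,5,6,7,8,8a-hexahydronaphthalen-1(4H)-one (trans-fused; 5α-H, 10β-CH3, 2α equatorial sulfone; key-step product) | CC1=CC[C@H]2C(C)(C)C[C@H](S(=O)(=O)c3ccccc3)C[C@]2(C)C1=O | intermediate
11 | tert-butyl hydroperoxide | CC(C)(C)OO | starting material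
12 | sulfonyl ene-dione: 2α-phenylsulfonyl-4,4,8,10-tetramethyl-trans-decal-7-ene-6,9-dione (5α-H, 10β-CH3) | CC1=CC(=O)[C@H]2C(C)(C)C[C@H](S(=O)(=O)c3ccccc3)C[C@]2(C)C1=O | intermediate
13 | sulfonyl 6,9-dione as C8-epimer mixture | CC1CC(=O)[C@H]2C(C)(C)C[C@H](S(=O)(=O)c3ccccc3)C[C@]2(C)C1=O | intermediate (not isolated)
14 | sulfonyl 6,9-dione: 2α-phenylsulfonyl-4,4,8α,10β-tetramethyl-trans-decalin-6,9-dione (5α-H, 8β-H) | C[C@@H]1CC(=O)[C@H]2C(C)(C)C[C@H](S(=O)(=O)c3ccccc3)C[C@]2(C)C1=O | intermediate
15 | sulfonyl hydroxy-decalone: 6β-hydroxy-2α-phenylsulfonyl-4,4,8α,10β-tetramethyl-trans-decalin-9-one | C[C@@H]1C[C@@H](O)[C@H]2C(C)(C)C[C@H](S(=O)(=O)c3ccccc3)C[C@]2(C)C1=O | intermediate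
16 | (4-bromobut-1-yn-1-yl)trimethylsilane | C[Si](C)(C)C#CCCBr | starting material
17 | 2α-phenylsulfonyl-9β-[4-(trimethylsilyl)but-3-ynyl]-4,4,8α,10β-tetramethyl-trans-decalin-6β,9α-diol | O[C@@H]1C[C@@H](C)[C@](O)(CCC#C[Si](C)(C)C)[C@@]2(C)C[C@@H](S(=O)(=O)c3ccccc3)CC(C)(C)[C@H]12 | intermediate
18 | 9β-(but-3-ynyl)-2α-phenylsulfonyl-4,4,8α,10β-tetramethyl-trans-decalin-6β,9α-diol | O[C@@H]1C[C@@H](C)[C@](O)(CCC#C)[C@@]2(C)C[C@@H](S(=O)(=O)c3ccccc3)CC(C)(C)[C@H]12 | intermediate (not isolated)
19 | 9β-(but-3-ynyl)-4,4,8α,10β-tetramethyl-trans-decalin-6β,9α-diol | O[C@@H]1C[C@@H](C)[C@](O)(CCC#C)[C@@]2(C)CCCC(C)(C)[C@H]12 | intermediate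
20 | acetic anhydride | CC(=O)OC(C)=O | starting material
21 | 6β-acetoxy-9β-(but-3-ynyl)-4,4,8α,10β-tetramethyl-trans-decalin-9α-ol | CC(=O)O[C@@H]1C[C@@H](C)[C@](O)(CCC#C)[C@@]2(C)CCCC(C)(C)[C@H]12 | intermediate
22 | spiro enol ether: 6β-acetoxy-decalin spiro-fused at C9 (oxygen α) to a 2-methyleneoxolane (C13=C16H2) | CC(=O)O[C@@H]1C[C@@H](C)[C@]2(CCC(=C)O2)[C@@]2(C)CCCC(C)(C)[C@H]12 | intermediate
23 | dichloroacetyl chloride | ClC(Cl)C(Cl)=O | starting material
24 | spiro α,α-dichlorocyclobutanone (ring C13–C14Cl2–C15(=O)–C16H2; C14 on the oxolane face toward C8, C16 toward C10) | CC(=O)O[C@@H]1C[C@@H](C)[C@]2(CC[C@]3(CC(=O)C3(Cl)Cl)O2)[C@@]2(C)CCCC(C)(C)[C@H]12 | intermediate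
25 | 3-chloroperoxybenzoic acid | OOC(=O)c1cccc(Cl)c1 | starting material
26 | 14,14-dichloro derivative of the target (lactone ring C13–C14Cl2–C15(=O)–O–C16H2) | CC(=O)O[C@@H]1C[C@@H](C)[C@]2(CC[C@]3(COC(=O)C3(Cl)Cl)O2)[C@@]2(C)CCCC(C)(C)[C@H]12 | intermediate
27 | target | CC(=O)O[C@@H]1C[C@@H](C)[C@]2(CC[C@]3(COC(=O)C3)O2)[C@@]2(C)CCCC(C)(C)[C@H]12 | target

Total step count: 14
Longest linear sequence: 14 steps (fully linear, 1 → 27)

Steps most likely to fail

Step 12. The two faces of the oxolane enol ether are flanked by similar groups (the C1 methylene on one side, the C17 methyl on the other), so the ketene may discriminate poorly between them. The exocyclic double bond may also migrate into the ring before it is trapped. The fallback sets out from 24 and comes back at 27. The cycloadduct 24 is taken on together with its C13 epimer F1, without separation. Zn dust in AcOH at rt removes both chlorines from either epimer and gives a single compound, the chlorine-free spirocyclobutanone F2, in which C13 is no longer a stereocentre because its two CH2 arms are constitutionally the same. A catalyst-controlled desymmetrising Baeyer–Villiger oxidation (chiral phosphoric acid with aqueous H2O2, or a Baeyer–Villiger monooxygenase) then chooses between the two arms and leads directly to 27. C13 is thereby set by the oxidant instead of by the cycloaddition, and both cycloadducts are used.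

Step 7. Hydride may attack the C9 carbonyl as well as the C6 carbonyl, so that the two ketones are not told apart cleanly. The fallback sets out from 12 and comes back at 15. In the ene-dione the C9 carbonyl is shielded by quaternary C10 and by the methyl-bearing alkene carbon C8, whereas the C6 carbonyl has only C5–H and C7–H next to it. A Luche reduction (NaBH4, CeCl3·7H2O, MeOH, −78 °C) should therefore reduce C6 first, from the α face, and give the 6β-hydroxy enone F3. Hydrogenation (H2, Pd/C, EtOAc) then saturates C7=C8 from the open α face, giving mainly the 8β-methyl hydroxy ketone F4. Equilibration with K2CO3 in MeOH moves the methyl to the equatorial 8α position and returns 15.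

Step 4. The tertiary radical may be reduced before it cyclises (net hydrogenation of the isopropenyl group), or hydrogen-atom transfer may reach the vinyl sulfone. The fallback sets out from 9 and comes back at 10. Markovnikov addition of HCl (HCl in Et2O, CH2Cl2, −30 °C) to the isopropenyl group, the only electron-rich alkene, gives the tertiary chloride F5. Slow addition of Bu3SnH with AIBN in benzene at 80 °C then generates the same C4 radical by chlorine abstraction at a low, controlled hydride concentration. The radical closes ring A in the same 6-endo mode and the α-sulfonyl radical takes hydrogen from the stannane, giving 10.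

Further compounds
F1 | step 12 | C13 epimer of spiro dichlorocyclobutanone 24 (C14 on the oxolane face toward C10) | CC(=O)O[C@@H]1C[C@@H](C)[C@]2(CC[C@@]3(CC(=O)C3(Cl)Cl)O2)[C@@]2(C)CCCC(C)(C)[C@H]12
F2 | step 12 | chlorine-free spirocyclobutanone (6β-acetoxy; C13 not a stereocentre) | CC(=O)O[C@@H]1C[C@@H](C)[C@]2(CCC3(CC(=O)C3)O2)[C@@]2(C)CCCC(C)(C)[C@H]12
F3 | step 7 | 6β-hydroxy-2α-phenylsulfonyl-4,4,8,10-tetramethyl-trans-decal-7-en-9-one | CC1=C[C@@H](O)[C@H]2C(C)(C)C[C@H](S(=O)(=O)c3ccccc3)C[C@]2(C)C1=O
F4 | step 7 | C8 epimer of 15 (8β-methyl hydroxy ketone) | C[C@H]1C[C@@H](O)[C@H]2C(C)(C)C[C@H](S(=O)(=O)c3ccccc3)C[C@]2(C)C1=O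
F5 | step 4 | tertiary chloride from 9 (2-chloropropan-2-yl group at C5) | CC1=CC[C@@H](C(C)(C)Cl)[C@](C)(CC(=C)S(=O)(=O)c2ccccc2)C1=O
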